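## Structural features

The target is a germacranolide: a ten-membered carbocycle (C1–C10) with a cis-fused α-methylene-γ-butyrolactone across C6–C7 (O on C6, C11–C13 on C7), methyls C14 on C10 and C15 on C4, an acetate on C3, a free hydroxyl on C8 and a (2R,3S)-2,3-dimethyloxirane-2-carboxylate on C9. The ring holds two trisubstituted Z olefins, C1=C10 and C4=C5, in a 1,5 relation through C2 and C3. C6, C7, C8 and C9 are contiguous stereocentres (6S,7R,8S,9S) and C3 (S) is separated from them by the C4=C5 bond; O3 and O6 lie on the same face of the planar C3–C4=C5–C6 unit, O6 and C11 are cis on C6–C7, and O8 and O9 are trans on the ring. Fragile groups are the exo-methylene lactone (nucleophiles, base), the epoxy ester (acid), the allylic esters on C3 and C9 (ionisation, migration to the neighbouring C8 hydroxyl) and the lactone itself (translactonisation to O8). The real difficulty is a flexible ten-membered ring with two Z trisubstituted olefins, each of which normally needs its own stereoselective olefination, and five stereocentres, one of them remote. The feature exploited is that C11 sits on C7, which is transannular (1,6) to C2: a bond C2–C11 turns the ring into a bicyclo[4.4.1]undecane built from two seven-membered rings (C11–C7–C6–C5–C4–C3–C2 and C11–C7–C8–C9–C10–C1–C2). In that bicycle each olefin lies in a seven-membered ring and can only be Z, C3 and C6 are the ends of a four-carbon bridge and C11 is a one-carbon carbonyl bridge, which is the retron of a [6+4] cycloaddition of a tropone (C11, C7, C8, C9, C10, C1, C2, C14) with a 1,4-dioxygenated 2-methylbutadiene (C3–C6, C15). In one sentence, the route is an exo [6+4] cycloaddition of 4-methyltropone with a 1,4-dioxygenated 2-methylbuta-1,3-diene, whose one-carbon bridge is cut later.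

## Logic of the disconnections

23 to 22: the O8–Si bond is cut. C8–OH must stay masked to the end because it would compete with O6 for the lactone and would form its own alkoxy radical. Nothing is gained in the skeleton. The forward step must be an acidic desilylation that causes neither acyl migration from O9 nor translactonisation.

22 to 21: the C11–C12 and C12–O6 bonds are cut and C12 leaves as carbon monoxide. The exo-methylene lactone is the most fragile group, so it is made last from an enol triflate and a free C6 hydroxyl. The forward step needs insertion into the vinyl triflate to be faster than ionisation of the two allylic esters, and it needs the cis relation of O6 and C11 to exist already.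

21 to 20 to 18: the O6–Si bond is cut, then the enol triflate is taken back to a methyl ketone on C7. The methyl ketone is exactly what bridge scission delivers. The forward enolisation must go to the methyl side and not to C7.

18 to 17: the C2–C11 bond is re-formed, so the ten-membered ring becomes the periphery of a bicyclo[4.4.1]undecane with a tertiary carbinol at C11. The gain is large: a flexible medium ring becomes a rigid bicycle whose two olefins are held Z by seven-membered rings and whose C11 is already on C7. The forward step must break C2–C11 and not C7–C11, return a hydrogen to C2 and leave the olefin geometry alone; this is why C8 and C9 must be sp3 before the scission, so that only C2 is allylic.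

17 to 16 to 11 + 15: the O8–Si bond is cut, then the C9–O ester bond. One anti opening of an exo vinyl epoxide by the acid gives the trans O8/O9 pair, the free O8–H and the acylated O9 together, and joins the side chain convergently. The forward step needs attack at the allylic carbon C9 with inversion. Because 15 is enantiopure, this step also separates the two enantiomeric series as diastereomers.

11 to 10 to 9: the C11–C13 bond (methyl) is cut, then the epoxide oxygen is removed. The methyl group converts the bridging ketone into the carbinol needed for scission and later becomes C13. The epoxidation must choose the cis-disubstituted C8=C9 bond over the trisubstituted C1=C10 and C4=C5 bonds and must come from the exo face.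

9 to 5 + 8 (key): the C2–C3 and C6–C7 bonds are cut. A bicycle with three stereocentres, two Z olefins and all eleven core carbons falls back to two flat achiral components. The forward step must control the orientation of the two unsymmetrical partners, [6+4] against [4+2], and exo against endo.

5 to 3 to 2 to 1: the one carbon inserted into the arene ring is removed (dihalocarbene ring expansion), then the dihydroarene is rearomatised. The carbene must add to the enol ether double bond so that the methyl group ends at C4 of the tropone.

8 to 7 to 6: the O–Si bond and the C5=C6 enol double bond are taken back to an enal, then the C4=C5 bond of the enal is cut by a Wittig retron. The enolisation must run towards the acetoxymethyl group and give the E,E diene.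

15 to 13 to 12: the acid is taken back to the epoxy alcohol and then to the allylic alcohol. The asymmetric epoxidation must give the (2S,3S) epoxy alcohol.

## Other disconnections considered

Alternative 1: Cut C6–C7 and the lactone C–O bond. The forward key step would be an intramolecular Nozaki–Hiyama–Kishi allylation–lactonisation (CrCl2, divalent chromium) of the ω-formyl 2-(bromomethyl)enoate A1 to give 22 directly. This is the first plan that comes to mind. The chosen plan is preferred because A1 needs each Z trisubstituted olefin from a separate stereoselective olefination and all three chain stereocentres from separate asymmetric steps in a long linear sequence. The ten-membered ring would then close against transannular strain, and the macrocyclic transition state gives no structural reason for the cis relation at C6/C7. In the chosen plan both olefin geometries are forced by ring size, and ring, C3, C6 and C7 come from one step.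

Alternative 2: Cut C6–C7 as the retron of a [2,3]-Wittig ring contraction. The forward key step would deprotonate the 13-membered bis-allylic ether A2 at C6 and contract it to the homoallylic alcohol A3. The easier 13-membered ether closure is attractive. The chosen plan is preferred because A2 has two competing allylic α-oxy positions (C6 and C13) and a competing [1,2] shift, and the strong base excludes the acetate and the epoxy ester. The 2-substituted allyl group on C7 would still have to be oxidised to the acrylate, and the Z olefins and the C3, C8, C9 centres would still be made one by one.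

Alternative 3: Add a transannular bond C4–C9 in the retro direction. The forward key step would be a Wharton–Grob fragmentation of the cis-decalin hydroxy mesylate A4, which forms C4=C5 stereospecifically (Z from the cis-fused conformer with equatorial mesylate) while C1=C10 is held Z by the six-membered ring, giving the cyclodecadienone A5. Geometry control is as good as in the chosen plan. The chosen plan is preferred because A4 carries seven stereocentres, of which three (C4, C5, C9) are sacrificial, and C9 returns as a ketone that must be reduced selectively next to C8. The outcome also depends on which chair conformer of the cis-decalin reacts, and the decalin takes many more steps than the two planar partners of the cycloaddition.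

Key step: step 6

Remark: the acyl group is read from the SMILES as the cis-dimethyl (2R,3S) epoxide and is made as such; germacrane numbering of 23 is used for all ring compounds from 9 on (in the bicycles C11 bridges C2 and C7); compounds 3 and 9–11 are racemic, their SMILES show the enantiomer that is carried on, and the single enantiomer is secured in step 11.

## Steps

Step 1
Reactants: 1 4-methylanisole
Product: 2 1-methoxy-4-methylcyclohexa-1,4-diene
Conditions: Li, NH3 (l), t-BuOH, THF, −78 to −33 °C
Reagents that add atoms: none
Why: Birch reduction; the donor substituents direct protonation so that both remaining double bonds carry the methoxy and the methyl group.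

Step 2
Reactants: 2 1-methoxy-4-methylcyclohexa-1,4-diene
Product: 3 (±)-7,7-dibromo-1-methoxy-4-methylbicyclo[4.1.0]hept-3-ene
Conditions: CHBr3, KOt-Bu, pentane, 0 °C
Reagents that add atoms: bromoform, BrC(Br)Br
Why: Electrophilic dibromocarbene should add to the enol ether double bond, the most electron-rich one; the cyclopropane can only be cis-fused.

Step 3
Reactants: 3 (±)-7,7-dibromo-1-methoxy-4-methylbicyclo[4.1.0]hept-3-ene
Product: 5 4-methyltropone (4-methylcyclohepta-2,4,6-trien-1-one), via 2-bromo-5-methylcyclohepta-2,5-dien-1-one 4 (not isolated)
Conditions: pyridine, 110 °C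
Reagents that add atoms: none
Why: Dihalocarbene ring expansion of a dihydroanisole: methoxy-assisted cyclopropyl-to-allyl opening with loss of bromide, O-demethylation to 4, then base-induced loss of HBr to the tropone. The former C4 methyl of 2 ends at C4 of the tropone.

Step 4
Reactants: 6 acetoxyacetone (2-oxopropyl acetate)
Product: 7 (2E)-4-acetoxy-3-methylbut-2-enal
Conditions: Ph3P=CHCHO, toluene, 90 °C
Reagents that add atoms: (triphenylphosphoranylidene)acetaldehyde, O=CC=P(c1ccccc1)(c1ccccc1)c1ccccc1
Why: Wittig olefination of an activated α-acyloxy ketone with the stabilised formyl ylide. The E/Z ratio does not matter because this double bond becomes the central single bond of 8.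

Step 5
Reactants: 7 (2E)-4-acetoxy-3-methylbut-2-enal
Product: 8 (1E,3E)-2-methyl-4-[(triethylsilyl)oxy]buta-1,3-dien-1-yl acetate
Conditions: Et3SiOTf, Et3N, Et2O, 0 to 25 °C
Reagents that add atoms: triethylsilyl trifluoromethanesulfonate, CC[Si](CC)(CC)OS(=O)(=O)C(F)(F)F
Why: Silyl dienol ether formation by O-silylation and γ-deprotonation; the acetoxymethyl protons are more acidic than the methyl protons and give the more substituted, doubly oxygenated diene. The E,E isomer should be favoured, and it is the only isomer that can reach the s-cis form needed in step 6.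

Step 6
Reactants: 5 4-methyltropone; 8 (1E,3E)-2-methyl-4-[(triethylsilyl)oxy]buta-1,3-dien-1-yl acetate
Product: 9 (±)-exo adduct, 4,8-dimethyl-11-oxo-10-[(triethylsilyl)oxy]bicyclo[4.4.1]undeca-2,4,8-trien-7-yl acetate (germacrane numbering: 3-OAc, 6-OSiEt3, C11 ketone bridging C2 and C7; C3, C6, C7 as in 23)
Conditions: toluene, BHT, 110 °C, sealed tube
Reagents that add atoms: none
Why: Thermal [6π+4π] cycloaddition: the triene of 5 (tropone C2–C7, which become C7, C8, C9, C10, C1 and C2) and the s-cis diene 8 (C3–C6) combine suprafacially on both partners through one concerted, asynchronous transition state in which the C2–C3 bond is more advanced; the closest known reaction type is the thermal exo [6+4] cycloaddition of tropone with 1-acetoxy- and 1-alkoxybutadienes. Both seven-membered rings of the bicyclo[4.4.1]undecane (C11 with C7–C6–C5–C4–C3–C2, and C11 with C7–C8–C9–C10–C1–C2) are closed by the cycloaddition itself and not by cyclisation of a chain, and their periphery is the complete ten-membered ring. The new C4=C5 bond lies in a seven-membered ring and can only be Z, and the C1=C10 bond is inherited from the tropone ring and is Z for the same reason. C3 and C6 are set cis to each other by the E,E geometry of 8 and the suprafacial addition; C7 and the temporary centre C2 are set relative to them by the exo transition state, in which the diene lies under the carbonyl group and avoids the repulsive secondary overlap of the endo mode, and this places O6 and C11 on the same side of C6–C7 as the cis-lactone needs. Regiochemistry is the selectivity that must be secured: the γ-carbon C3 of the silyl dienol ether is by far the more nucleophilic terminus (the charge it leaves is stabilised by the methyl on C4 and the silyloxy group on C6), and it should bond to the tropone terminus whose attack puts no negative charge on the methyl-bearing carbon, which is the terminus that becomes C2. Periselectivity ([6+4] against [4+2] and [8+2]) should follow the known preference of tropone with 1-oxygenated acyclic dienes, and a [4+2] adduct of the bicyclo[3.2.2] type can still reach 9 by [3,3] shift on further heating. The product is racemic.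

Step 7
Reactants: 9 (±)-exo [6+4] adduct
Product: 10 (±)-8,9-epoxide of 9, oxirane oxygen on the exo face (anti to the C7–C6 and C2–C3 bonds)
Conditions: rac-[Ti(μ-O)(salalen)]2 (3 mol %; salalen from trans-cyclohexane-1,2-diamine and 3-phenylsalicylaldehyde), 30% aq. H2O2, CH2Cl2, 25 °C
Reagents that add atoms: hydrogen peroxide, OO
Why: Titanium salalen/H2O2 epoxidation, a catalyst class that oxidises terminal and cis-1,2-disubstituted olefins and is sluggish towards trisubstituted ones, so C8=C9 should react before C1=C10 and the oxygen-flanked C4=C5. The oxygen should come from the face opposite the two pseudo-axial bonds C7–C6 and C2–C3, which sets C8 as in 23.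

Step 8
Reactants: 10 (±)-8,9-epoxide
Product: 11 (±)-11-hydroxy-11-methyl derivative of 10 (tertiary carbinol at the bridge; either configuration at C11)
Conditions: MeLi, CeCl3, THF, −78 °C; aq. NH4Cl
Reagents that add atoms: methyllithium, [Li]C
Why: 1,2-Addition of the organocerium reagent to the strained, non-enolisable bridging ketone; at −78 °C the acetate and the epoxide should not react. The new centre at C11 is destroyed in step 13, so its configuration does not matter.

Step 9
Reactants: 12 (E)-2-methylbut-2-en-1-ol
Product: 13 [(2S,3S)-2,3-dimethyloxiran-2-yl]methanol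
Conditions: Ti(OiPr)4 (5 mol %), L-(+)-diethyl tartrate (6 mol %), t-BuOOH, 4 Å MS, CH2Cl2, −20 °C
Reagents that add atoms: tert-butyl hydroperoxide, CC(C)(C)OO
Why: Sharpless asymmetric epoxidation; the L-(+)-tartrate delivers oxygen to the face that gives the (2S,3S) epoxy alcohol, and the E olefin fixes the cis relation of the two methyl groups.

Step 10
Reactants: 13 [(2S,3S)-2,3-dimethyloxiran-2-yl]methanol
Product: 15 (2R,3S)-2,3-dimethyloxirane-2-carboxylic acid, via (2R,3S)-2,3-dimethyloxirane-2-carbaldehyde 14 (not isolated)
Conditions: RuCl3 (2 mol %), NaIO4, MeCN–EtOAc–H2O, 0 °C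
Reagents that add atoms: water, O
Why: Ruthenium tetroxide oxidation of a primary alcohol through the aldehyde hydrate; the epoxide and both stereocentres are untouched (the descriptor at C2 changes only by priority).

Step 11
Reactants: 11 (±)-epoxy carbinol; 15 (2R,3S)-2,3-dimethyloxirane-2-carboxylic acid
Product: 16 C9 ester, C8 alcohol (bicyclic; C3, C6, C7, C8, C9 as in 23)
Conditions: 15 (1.5 equiv), Cs2CO3 (0.3 equiv), DMF, 60 °C; chromatography
Reagents that add atoms: none
Why: SN2 opening of the vinyl epoxide by the carboxylate at the allylic carbon C9 with inversion, which sets C9, gives the trans O8/O9 pair and leaves O8 free. The tertiary carbinol cannot reach the back side of either epoxide carbon. Each enantiomer of 11 gives one diastereomer, and the one from the unwanted enantiomer is removed by chromatography, so 16 is a single enantiomer.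

Step 12
Reactants: 16 C9 ester, C8 alcohol
Product: 17 8-O-tert-butyldimethylsilyl ether of 16
Conditions: t-BuMe2SiOTf, 2,6-lutidine, CH2Cl2, −78 °C
Reagents that add atoms: tert-butyldimethylsilyl trifluoromethanesulfonate, CC(C)(C)[Si](C)(C)OS(=O)(=O)C(F)(F)F
Why: Silylation of the secondary hydroxyl; the tertiary bridge carbinol, flanked by two bridgeheads, should stay free.

Step 13
Reactants: 17 silyl ether with free C11 carbinol
Product: 18 (1(10)Z,4Z)-7-acetyl-cyclodeca-1(10),4-diene (monocyclic; 3-OAc, 6-OSiEt3, 8-OSiMe2t-Bu, 9-epoxy ester; stereocentres as in 23)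
Conditions: [Ir(dF(CF3)ppy)2(5,5'-d(CF3)bpy)]PF6 (2 mol %), 2,4,6-triisopropylbenzenethiol (20 mol %), Bu4N[(BuO)2PO2] (20 mol %), PhCF3, blue LED, 25 °C
Reagents that add atoms: none
Why: Redox-neutral ring-opening isomerisation of a tertiary cycloalkanol: proton-coupled electron transfer gives the C11 alkoxy radical, and β-scission breaks C2–C11 (allylic radical, release of the bridge) rather than C7–C11 (unstabilised, both neighbours sp3). The thiol returns a hydrogen atom to the less hindered terminus C2, giving C2H2 and the methyl ketone on C7. The allyl radical keeps the ring-imposed Z geometry of C1=C10, and Z,Z is also the stable geometry of the ten-membered ring.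

Step 14
Reactants: 18 methyl ketone
Product: 20 enol triflate of 18 (7-[1-(trifluoromethanesulfonyloxy)vinyl]), via kinetic potassium enolate 19 (not isolated)
Conditions: KN(SiMe3)2, THF, −78 °C; then PhNTf2
Reagents that add atoms: N-phenylbis(trifluoromethanesulfonimide), O=S(=O)(N(c1ccccc1)S(=O)(=O)C(F)(F)F)C(F)(F)F
Why: Kinetic deprotonation at the methyl group (the tertiary C7–H is hindered) and O-triflation; enolisation away from C7 also avoids β-elimination of O6 or O8.

Step 15
Reactants: 20 enol triflate
Product: 21 C6 alcohol (triethylsilyl group removed)
Conditions: HF·pyridine, pyridine, THF, 0 °C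
Reagents that add atoms: none
Why: Selective cleavage of the more labile secondary triethylsilyl ether in the presence of the hindered tert-butyldimethylsilyl ether on O8.

Step 16
Reactants: 21 C6 alcohol with enol triflate
Product: 22 8-O-tert-butyldimethylsilyl ether of the target lactone
Conditions: Pd(PPh3)4 (5 mol %), CO (1 atm), Et3N, MeCN, 50 °C
Reagents that add atoms: carbon monoxide, [C-]#[O+]
Why: Carbonylative lactonisation: oxidative addition of zerovalent palladium into the vinyl triflate, CO insertion and capture of the acyl complex by the C6 hydroxyl give the α-methylene-γ-butyrolactone, cis-fused because C6 and C7 are already set. O8 is silylated, so the isomeric 8,12-lactone cannot form; the CO atmosphere and low temperature should disfavour ionisation of the allylic esters.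

Step 17
Reactants: 22 silylated lactone
Product: 23 target, (1(10)Z,4Z)-(3S,6S,7R,8S,9S)-3-acetoxy-8-hydroxy-9-{[(2R,3S)-2,3-dimethyloxiran-2-yl]carbonyloxy}germacra-1(10),4,11(13)-trien-12,6-olide
Conditions: HF·pyridine, THF, 25 °C
Reagents that add atoms: none
Why: Acidic fluoride desilylation; the absence of base should prevent acyl migration from O9 to O8, translactonisation and conjugate addition to the methylene lactone.

## Compound list

1 | 4-methylanisole | COc1ccc(C)cc1 | starting material
2 | 1-methoxy-4-methylcyclohexa-1,4-diene | COC1=CCC(C)=CC1 | intermediate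
3 | (±)-7,7-dibromo-1-methoxy-4-methylbicyclo[4.1.0]hept-3-ene (cis-fused; one enantiomer drawn) | CO[C@@]12CC=C(C)C[C@@H]1C2(Br)Br | intermediate
4 | 2-bromo-5-methylcyclohepta-2,5-dien-1-one (not isolated) | O=C1CC=C(C)CC=C1Br | intermediate
5 | 4-methyltropone (4-methylcyclohepta-2,4,6-trien-1-one) | O=C1C=CC(C)=CC=C1 | intermediate
6 | acetoxyacetone (2-oxopropyl acetate) | CC(=O)COC(C)=O | starting material
7 | (2E)-4-acetoxy-3-methylbut-2-enal | O=C/C=C(\C)COC(C)=O | intermediate
8 | (1E,3E)-2-methyl-4-[(triethylsilyl)oxy]buta-1,3-dien-1-yl acetate | CC(=O)O/C=C(C)/C=C/O[Si](CC)(CC)CC | intermediate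
9 | (±)-exo [6+4] adduct, 4,8-dimethyl-11-oxo-10-[(triethylsilyl)oxy]bicyclo[4.4.1]undeca-2,4,8-trien-7-yl acetate (C3, C6, C7 as in 23; enantiomer carried on is drawn) | [C@H]1(O[Si](CC)(CC)CC)C=C(C)[C@@H](OC(C)=O)[C@@H]2C=C(C)C=C[C@H]1C2=O | intermediate
10 | (±)-8,9-exo-epoxide of 9 (enantiomer carried on is drawn) | [C@H]1(O[Si](CC)(CC)CC)C=C(C)[C@@H](OC(C)=O)[C@@H]2C=C(C)[C@H]3O[C@H]3[C@H]1C2=O | intermediate
11 | (±)-11-hydroxy-11-methyl derivative of 10 (C11 configuration immaterial and left open; enantiomer carried on is drawn) | [C@H]1(O[Si](CC)(CC)CC)C=C(C)[C@@H](OC(C)=O)[C@@H]2C=C(C)[C@H]3O[C@H]3[C@H]1C2(C)O | intermediate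
12 | (E)-2-methylbut-2-en-1-ol | C/C=C(\C)CO | starting material
13 | [(2S,3S)-2,3-dimethyloxiran-2-yl]methanol | OC[C@]1(C)O[C@H]1C | intermediate
14 | (2R,3S)-2,3-dimethyloxirane-2-carbaldehyde (not isolated) | O=C[C@]1(C)O[C@H]1C | intermediate
15 | (2R,3S)-2,3-dimethyloxirane-2-carboxylic acid | OC(=O)[C@]1(C)O[C@H]1C | intermediate
16 | bicyclic C9 (2R,3S)-epoxy ester with free C8–OH and C11 carbinol (3-OAc, 6-OSiEt3; single enantiomer; C11 left open) | [C@H]1(O[Si](CC)(CC)CC)C=C(C)[C@@H](OC(C)=O)[C@@H]2C=C(C)[C@H](OC(=O)[C@]3(C)O[C@H]3C)[C@@H](O)[C@H]1C2(C)O | intermediate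
17 | 8-O-tert-butyldimethylsilyl ether of 16 | [C@H]1(O[Si](CC)(CC)CC)C=C(C)[C@@H](OC(C)=O)[C@@H]2C=C(C)[C@H](OC(=O)[C@]3(C)O[C@H]3C)[C@@H](O[Si](C)(C)C(C)(C)C)[C@H]1C2(C)O | intermediate
18 | (1(10)Z,4Z)-7-acetyl-3-acetoxy-6-(triethylsilyloxy)-8-(tert-butyldimethylsilyloxy)-9-epoxyacyloxy-4,10-dimethylcyclodeca-1(10),4-diene (stereocentres as in 23) | [C@H]1(O[Si](CC)(CC)CC)/C=C(/C)[C@@H](OC(C)=O)C/C=C(/C)[C@H](OC(=O)[C@]2(C)O[C@H]2C)[C@@H](O[Si](C)(C)C(C)(C)C)[C@H]1C(C)=O | intermediate
19 | kinetic potassium enolate of 18 (not isolated) | [C@H]1(O[Si](CC)(CC)CC)/C=C(/C)[C@@H](OC(C)=O)C/C=C(/C)[C@H](OC(=O)[C@]2(C)O[C@H]2C)[C@@H](O[Si](C)(C)C(C)(C)C)[C@H]1C([O-])=C.[K+] | intermediate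
20 | enol triflate of 18 | [C@H]1(O[Si](CC)(CC)CC)/C=C(/C)[C@@H](OC(C)=O)C/C=C(/C)[C@H](OC(=O)[C@]2(C)O[C@H]2C)[C@@H](O[Si](C)(C)C(C)(C)C)[C@H]1C(=C)OS(=O)(=O)C(F)(F)F | intermediate
21 | C6 alcohol of 20 | [C@H]1(O)/C=C(/C)[C@@H](OC(C)=O)C/C=C(/C)[C@H](OC(=O)[C@]2(C)O[C@H]2C)[C@@H](O[Si](C)(C)C(C)(C)C)[C@H]1C(=C)OS(=O)(=O)C(F)(F)F | intermediate
22 | 8-O-tert-butyldimethylsilyl ether of the target | C=C1C(=O)O[C@H]2/C=C(/C)[C@@H](OC(C)=O)C/C=C(/C)[C@H](OC(=O)[C@]3(C)O[C@H]3C)[C@@H](O[Si](C)(C)C(C)(C)C)[C@@H]12 | intermediate
23 | (1(10)Z,4Z)-(3S,6S,7R,8S,9S)-3-acetoxy-8-hydroxy-9-{[(2R,3S)-2,3-dimethyloxiran-2-yl]carbonyloxy}germacra-1(10),4,11(13)-trien-12,6-olide | C=C1C(=O)O[C@H]2/C=C(/C)[C@@H](OC(C)=O)C/C=C(/C)[C@H](OC(=O)[C@]3(C)O[C@H]3C)[C@@H](O)[C@@H]12 | target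

## Step count and least certain steps

Total: 17 steps. Longest linear sequence: 13 steps (1, 2, 3, 6, 7, 8, 11, 12, 13, 14, 15, 16, 17).

Step 6 (key step). The most likely failure is weak discrimination between the two tropone termini, because the methyl group of 5 is remote from both, so the head-to-head orientation may compete; diversion into the [4+2] or [8+2] manifold is the second risk. The fallback uses a bromine atom as a removable regiochemical marker. It sets out from 3: ring opening without base (AgNO3, aqueous acetone) should stop at 4, which is isolated, and dehydrogenation with DDQ should give 2-bromo-5-methyltropone F1, with the halogen on the terminus that becomes C7. 2-Halotropones are attacked by nucleophiles at the unsubstituted α-carbon, so C3 of 8 should be steered to the terminus that becomes C2, and cycloaddition of F1 with 8 (toluene, 110 °C) should give the C7-bromo adduct F2. Bu3SnH/AIBN then removes the bridgehead halogen and the route is rejoined at 9.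

Step 7. The risk is insufficient site selectivity, with oxidation of the more electron-rich C1=C10 bond, or low reactivity of the hindered cis olefin towards the bulky catalyst. The fallback uses the intrinsic reactivity order instead of fighting it and sets out from 9. OsO4 (cat.)/N-methylmorpholine N-oxide should dihydroxylate the most electron-rich C1=C10 bond to the 1,10-diol F3, which thiocarbonyldiimidazole converts into the cyclic thiocarbonate F4. mCPBA should then epoxidise C8=C9, the only remaining unhindered nucleophilic olefin, from the exo face to the thiocarbonate epoxide F5. Corey–Hopkins olefination (1,3-dimethyl-2-phenyl-1,3,2-diazaphospholidine, THF, 40 °C), a stereospecific syn elimination, restores the Z C1=C10 bond and rejoins the route at 10.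

Step 11. The risk is that the hindered carboxylate fails to reach C9 from the endo face or attacks C1 in an SN2' sense, and that the triethylsilyl ether is lost in the buffered acid. The fallback separates ring opening from acylation and sets out from 11. Hydrolytic opening with the smallest nucleophile (H2O, Sc(OTf)3 5 mol %, THF, 0 °C) should give the trans-8,9-diol F6. Yamaguchi acylation (2,4,6-trichlorobenzoyl chloride, Et3N, DMAP) with 15 should then occur at the allylic C9 hydroxyl, which is less hindered than the C8 hydroxyl next to the bridgehead, and after separation of the diastereomers the route is rejoined at 16.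

Step 13. The risk is hydrogen-atom return at C10 instead of C2 (olefin transposition) or inefficient formation of the alkoxy radical because the excited catalyst is quenched by the olefins. The fallback uses stoichiometric hypoiodite fragmentation with halogen capture and sets out from 17: PhI(OAc)2, I2 and visible light should cleave the same C2–C11 bond and trap the allyl radical as the allylic iodide F7. Bu3SnH/Et3B, a bulky hydrogen donor that favours the less hindered C2 terminus, then reduces the iodide and rejoins the route at 18.

Step 16. The risk is ionisation of the allylic esters at C3 and C9 by zerovalent palladium, leading to loss or 1,3-transposition of an ester, in competition with insertion into the triflate. The fallback is palladium-free and sets out from 18. The kinetic potassium enolate (KN(SiMe3)2, −78 °C) is hydroxylated with 2-(phenylsulfonyl)-3-phenyloxaziridine to the hydroxymethyl ketone F8. Methylenation with Ph3P=CH2 gives the 2-substituted allylic alcohol F9, and HF·pyridine/pyridine removes the triethylsilyl group to give the diol F10. TEMPO/PhI(OAc)2 then oxidises the primary allylic alcohol and the lactol it forms with the C6 hydroxyl, and the route is rejoined at 22.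

## Further compounds

F1 | step 6 | 2-bromo-5-methyltropone | O=C1C(Br)=CC=C(C)C=C1
F2 | step 6 | C7-bromo analogue of 9 (bridgehead bromide) | [C@H]1(O[Si](CC)(CC)CC)C=C(C)[C@@H](OC(C)=O)[C@@H]2C=C(C)C=C[C@@]1(Br)C2=O
F3 | step 7 | 1,10-exo-cis-diol of 9 | [C@H]1(O[Si](CC)(CC)CC)C=C(C)[C@@H](OC(C)=O)[C@@H]2[C@@H](O)[C@@](C)(O)C=C[C@H]1C2=O
F4 | step 7 | cyclic 1,10-thiocarbonate of F3 | [C@H]1(O[Si](CC)(CC)CC)C=C(C)[C@@H](OC(C)=O)[C@@H]2[C@H]3OC(=S)O[C@@]3(C)C=C[C@H]1C2=O
F5 | step 7 | 8,9-exo-epoxide of F4 | [C@H]1(O[Si](CC)(CC)CC)C=C(C)[C@@H](OC(C)=O)[C@@H]2[C@H]3OC(=S)O[C@@]3(C)[C@H]4O[C@H]4[C@H]1C2=O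
F6 | step 11 | trans-8,9-diol from hydrolysis of 11 (C11 left open) | [C@H]1(O[Si](CC)(CC)CC)C=C(C)[C@@H](OC(C)=O)[C@@H]2C=C(C)[C@H](O)[C@@H](O)[C@H]1C2(C)O
F7 | step 13 | 2-iodo derivative of 18 (allylic iodide, C2 configuration open) | [C@H]1(O[Si](CC)(CC)CC)/C=C(/C)[C@@H](OC(C)=O)C(I)/C=C(/C)[C@H](OC(=O)[C@]2(C)O[C@H]2C)[C@@H](O[Si](C)(C)C(C)(C)C)[C@H]1C(C)=O
F8 | step 16 | hydroxymethyl ketone from 18 | [C@H]1(O[Si](CC)(CC)CC)/C=C(/C)[C@@H](OC(C)=O)C/C=C(/C)[C@H](OC(=O)[C@]2(C)O[C@H]2C)[C@@H](O[Si](C)(C)C(C)(C)C)[C@H]1C(=O)CO
F9 | step 16 | 2-substituted allylic alcohol from F8 | [C@H]1(O[Si](CC)(CC)CC)/C=C(/C)[C@@H](OC(C)=O)C/C=C(/C)[C@H](OC(=O)[C@]2(C)O[C@H]2C)[C@@H](O[Si](C)(C)C(C)(C)C)[C@H]1C(=C)CO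
F10 | step 16 | C6,C12-diol from F9 | [C@H]1(O)/C=C(/C)[C@@H](OC(C)=O)C/C=C(/C)[C@H](OC(=O)[C@]2(C)O[C@H]2C)[C@@H](O[Si](C)(C)C(C)(C)C)[C@H]1C(=C)CO
A1 | alternative 1 | ω-formyl (Z)-2-(bromomethyl)enoate, precursor of the chromium-mediated macrocyclisation | O=C/C=C(/C)[C@@H](OC(C)=O)C/C=C(/C)[C@H](OC(=O)[C@]1(C)O[C@H]1C)[C@@H](O[Si](C)(C)C(C)(C)C)/C=C(\CBr)C(=O)OC
A2 | alternative 2 | 13-membered bis-allylic ether | O1C/C=C(/C)[C@@H](O[Si](C)(C)C(C)(C)C)C/C=C(/C)[C@H](OCOC)[C@@H](OCOC)/C=C(\COCc2ccc(OC)cc2)C1
A3 | alternative 2 | ring-contracted ten-membered homoallylic alcohol | [C@H]1(O)/C=C(/C)[C@@H](O[Si](C)(C)C(C)(C)C)C/C=C(/C)[C@H](OCOC)[C@@H](OCOC)[C@H]1C(=C)COCc1ccc(OC)cc1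
A4 | alternative 3 | cis-decalin hydroxy mesylate (C4–C9 bonded) | C[C@@]12[C@H](OS(C)(=O)=O)[C@H](O[Si](C)(C)C(C)(C)C)[C@H](CC(=O)OC)[C@H](O[Si](C)(C)C(C)(C)C)[C@]1(O)C(C)=CC[C@@H]2OC(C)=O
A5 | alternative 3 | (1(10)Z,4Z)-cyclodecadien-9-one from fragmentation | [C@H]1(O[Si](C)(C)C(C)(C)C)/C=C(/C)[C@@H](OC(C)=O)C/C=C(/C)C(=O)[C@@H](O[Si](C)(C)C(C)(C)C)[C@H]1CC(=O)OC
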